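## The problem

Compound 14, (3R)-8-hydroxy-3-(11-hydroxyundecyl)-6-methoxy-3,4-dihydro-1H-isochromen-1-one, is a 3,4-dihydroisocoumarin. A resorcinol-type arene (ring A) is fused through C4a and C8a to a δ-lactone (ring B), and C3 carries an unbranched eleven-carbon chain (C1′–C11′) that ends in a primary alcohol. A synthesis has to decide which ring-B bond closes the ring and at what oxidation level C1 arrives. It also has to tell the two ring-A oxygens apart, since C6 is a methyl ether and C8 a free phenol. C3 (R) is the only stereocentre, so nothing in the molecule can relay its configuration. It is a secondary carbinol flanked by two methylene groups (C4 and C1′) of similar size, which makes asymmetric reduction of the corresponding ketone a poor choice, so the configuration is better bought. The lactone is open to hydroxide and strong base, the electron-rich ring A is sensitive to oxidants and electrophiles, and the primary alcohol must be masked while C1 is oxidised. Two features of the structure help. The C8 oxygen is peri to the C1 carbonyl, so a chelating Lewis acid can unmask it selectively. C8a is ortho to the C8 oxygen and para to the C6 oxygen, and in a 3,5-dimethoxyphenyl precursor the two carbons ortho to the side chain are equivalent. A one-carbon electrophile tethered to the C3 oxygen can therefore reach only this doubly activated position and can only form the six-membered ring B.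

## Retrosynthesis

**14 back to 12.** No skeletal bond is cut. The primary alcohol of 14 is taken back to a triisopropylsilyl ether (13) and the C8 phenol to its methyl ether (12). The silyl ether has to outlast a Grignard reagent, a silyl triflate and an oxidant. The C8 methyl ether is the one aryl ether that a boron trihalide cleaves selectively, because it is chelated with the lactone carbonyl. Precursor 12 has both phenol oxygens as methyl ethers, which restores the local symmetry of ring A.

**12 back to 11.** The C1 carbonyl is taken back to a methylene group, giving isochroman 11. This lets the C8a–C1 bond be made at the formaldehyde oxidation level, where electrophilic closure onto the arene is most reliable. The forward oxidation must pick C1, which is activated by both O2 and ring A, over C4, which is activated by ring A alone.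

**11 back to 10.** This is the key cut, the C8a–C1 bond. The precursor 10 is the methoxymethyl ether of an open-chain 1-aryl-2-alkanol, so ring B disappears and no ring-fused intermediate is needed before this point. Cutting C1–O2 (lactonisation) or C3–C4 instead would require a 1,2,3,5-tetrasubstituted arene that already carries a carboxyl carbon; cutting C8a–C1 needs only a symmetrical 3,5-dimethoxyphenyl group. The forward reaction has to ionise the acetal, close onto the arene once, and leave the silyl ether and C3 untouched.

**10 back to 9.** The O2–C1 bond is cut, a routine methoxymethylation of secondary alcohol 9.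

**9 back to 7 and 8.** The C1′–C2′ bond of the side chain is cut. This gives the enantiopure benzyl oxirane 7 and the Grignard reagent 8, which comes from silyl ether 2 and in turn from bromo alcohol 1. Reduction of a benzyl alkyl ketone was the neighbouring option, but its two methylene substituents offer a catalyst or enzyme little to distinguish. An epoxide opening at the unsubstituted carbon leaves the C3–O bond alone, so the configuration is whatever the epoxide had. The forward step needs terminal attack only.

**7 back to 5 and 4.** The C4–C4a bond is cut. Aryl Grignard reagent 5, made from bromide 3, opens (S)-epichlorohydrin 4 at the epoxide carbon to give chlorohydrin 6, and base closes the new oxirane. All three building blocks (1, 3, 4) are purchased, and the only stereocentre comes from 4.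

## Roads not taken

**Alternative 1:** Here the C3–O2 bond is traced back to a carbon–carbon bond of a twelve-membered ring ketone, A1, which carries the ring-A benzoate on its α-arylmethyl group. In the forward direction a peracid inserts oxygen on the more substituted side of A1, with retention, and gives the thirteen-membered lactone A2.
- Merits: C3 and the whole chain come from one inexpensive carbocycle, the terminal oxygen arrives as the lactone carbonyl, and C1 is a benzoate from the start, so no late benzylic oxidation is needed. In oxidation-state economy at C1 this road is better than the chosen one.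
- Weak points: the stereocentre of A1 sits α to a ketone. It has to be made by auxiliary-based asymmetric alkylation of a macrocyclic enolate with a hindered ortho,ortho′-disubstituted benzylic halide and then kept from epimerising. Large-ring ketones undergo the oxygen insertion slowly and call for strong peracids, which a dimethoxyarene tolerates poorly. After the key step two esters (the macrolactone and the methyl benzoate) must be told apart before ring B can form, and the C8 ether still has to be cleaved.
- Comparison: the chosen plan pays for its late oxidation of 11 with a stereocentre that is purchased, is never adjacent to a carbonyl group, and goes through a key step with no selectivity question. The step count of this alternative is not lower.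

**Alternative 2:** C3–C4 and C1–O2 are cut together. A chiral squaramide–amine catalyst would make the enolised anhydride A3 add through C4 to aldehyde A4, the new alkoxide would acylate C1, and the product would be acid A5.
- Merits: this is the most convergent road. Ring B, the C3 stereocentre and the correct oxidation level at C1 arise in one catalytic step, and the benzyl ether is removed by neutral hydrogenolysis. In convergence and step count on paper it is better than the chosen plan.
- Weak points: enantioselective versions of this annulation are established for aromatic aldehydes, whereas A4 is a linear, enolisable aliphatic aldehyde prone to self-condensation and offering little facial bias. The two methoxy groups make A3 less acidic and less electrophilic, and A3 itself takes several steps to make. The C4 carboxyl of A5 must then be removed: under heat or base the C4 anion can expel the C3 carboxylate and open ring B, so a radical decarboxylation with its own activation step would be needed.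
- Comparison: the chosen plan sets against this a certain enantiomeric purity and reactions that all lie within their known substrate range.

**Alternative 3:** The cut is inside ring A, at C4a–C8a. Mild base would make the diketo-dioxinone A6 undergo intramolecular aldol addition, dehydration and aromatisation to the benzodioxinone A7.
- Merits: ring A is born with its oxygens differentiated. The future C6 phenol is free for methylation, and the C8 oxygen and C1 carboxyl are tied up in the acetonide. After desilylation the C3 alkoxide would open the dioxinone and give ring B with the C8 phenol free, so neither a demethylation nor an oxidation is needed. In functional-group logic this road is better than the chosen plan.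
- Weak points: A6 must be assembled from a keto-dioxinone and an activated (R)-3-silyloxy acid that needs its own asymmetric step and chain construction. A6 contains a β-silyloxy ketone that can eliminate under the basic conditions of the key step, and it is a tautomeric mixture that is hard to purify. The route is several steps longer.
- Comparison: the chosen plan buys ring A and reaches the target in eight steps, at the price of one oxidation (step 6) and one selective demethylation (step 7).

Key step: step 5

Assumption: (S)-epichlorohydrin 4 is purchased in high enantiomeric purity, so the configuration of 14 rests on that purchased stereocentre.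

## Route

Step 1
Reactants: 1 10-bromodecan-1-ol
Product: 2 [(10-bromodecyl)oxy]tri(propan-2-yl)silane
Conditions: i-Pr3SiCl, imidazole, DMF, 0 °C → rt
Reagents that add atoms: chlorotri(propan-2-yl)silane, CC(C)[Si](Cl)(C(C)C)C(C)C
Why: Imidazole-mediated silylation of a primary alcohol; the hindered triisopropylsilyl ether is chosen because it must survive Grignard formation, a silyl triflate, permanganate and BCl3.

Step 2
Reactants: 3 1-bromo-3,5-dimethoxybenzene; 4 (S)-epichlorohydrin [(2S)-2-(chloromethyl)oxirane]
Product: 7 (2S)-2-[(3,5-dimethoxyphenyl)methyl]oxirane, via (3,5-dimethoxyphenyl)magnesium bromide 5 (not isolated), via chlorohydrin alkoxide 6 (not isolated)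
Conditions: Mg, I2 (cat.), THF, reflux; then 4, CuI (10 mol %), THF, −40 → 0 °C; then NaOH (2 M aq.), rt
Reagents that add atoms: none
Why: Grignard formation, CuI-catalysed SN2 opening of the epoxide at its unsubstituted carbon, then intramolecular Williamson closure of the chlorohydrin by hydroxide; the C–O bond at the stereocentre is never broken, so (S)-4 should give (S)-7.

Step 3
Reactants: 2 [(10-bromodecyl)oxy]tri(propan-2-yl)silane; 7 (2S)-2-[(3,5-dimethoxyphenyl)methyl]oxirane
Product: 9 (2R)-1-(3,5-dimethoxyphenyl)-13-{[tri(propan-2-yl)silyl]oxy}tridecan-2-ol, via alkylmagnesium bromide 8 (not isolated)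
Conditions: 2, Mg, THF, 50 °C; then 7, CuI (10 mol %), THF, −30 → 0 °C
Reagents that add atoms: none
Why: CuI-catalysed Grignard opening of a monosubstituted epoxide at the terminal carbon (SN2); the carbinol C–O bond is untouched, and the descriptor changes from S to R only because the substituent priorities change.

Step 4
Reactants: 9 (2R)-1-(3,5-dimethoxyphenyl)-13-{[tri(propan-2-yl)silyl]oxy}tridecan-2-ol
Product: 10 1-[(2R)-2-(methoxymethoxy)-13-{[tri(propan-2-yl)silyl]oxy}tridecyl]-3,5-dimethoxybenzene
Conditions: MeOCH2Cl, i-Pr2NEt, CH2Cl2, 0 °C → rt
Reagents that add atoms: chloromethyl methyl ether, COCCl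
Why: Methoxymethyl ether formation by alkylation of the secondary alcohol with an α-chloro ether under amine base; this puts O2–C1 in place at the formaldehyde oxidation level without touching C3.

Step 5
Reactants: 10 1-[(2R)-2-(methoxymethoxy)-13-{[tri(propan-2-yl)silyl]oxy}tridecyl]-3,5-dimethoxybenzene
Product: 11 (3R)-6,8-dimethoxy-3-(11-{[tri(propan-2-yl)silyl]oxy}undecyl)-3,4-dihydro-1H-isochromene
Conditions: Me3SiOSO2CF3 (0.2 equiv), MeCN, 0 °C, 0.02 M
Reagents that add atoms: none
Why: The silyl triflate silylates the methoxy oxygen of the acetal and methoxytrimethylsilane departs, leaving the oxocarbenium ion O2=C1 tethered to C3. The arene attacks this cation through the carbon ortho to the side chain, which is ortho to one methoxy group and para to the other, and proton loss restores aromaticity; the triflic acid released converts methoxytrimethylsilane into methanol and the silyl triflate, so a fraction of an equivalent of promoter should suffice. The closest known reaction type is the oxa-Pictet–Spengler cyclisation of methoxymethyl ethers of 2-arylethanols to isochromans, an intramolecular Friedel–Crafts alkylation. Ring B closes in a 6-endo-trig mode, since both atoms of the O2=C1 double bond lie inside the new ring. No stereocentre is formed, and C3 keeps its configuration because its C–O bond is never broken; ionisation on the other side of the acetal only releases a methoxymethyl cation reversibly. The step needs regioselectivity and mono-alkylation: the two carbons ortho to the chain are equivalent by the local symmetry of the 3,5-dimethoxyphenyl ring, the carbon between the two methoxy groups cannot be reached by the two-atom tether, and dilution favours ring closure over intermolecular arylation. The hindered triisopropylsilyl ether is not expected to exchange with the silyl triflate at 0 °C.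

Step 6
Reactants: 11 (3R)-6,8-dimethoxy-3-(11-{[tri(propan-2-yl)silyl]oxy}undecyl)-3,4-dihydro-1H-isochromene
Product: 12 (3R)-6,8-dimethoxy-3-(11-{[tri(propan-2-yl)silyl]oxy}undecyl)-3,4-dihydro-1H-isochromen-1-one
Conditions: KMnO4, BnEt3NCl (cat.), CH2Cl2, rt
Reagents that add atoms: potassium permanganate, [K+].[O-][Mn](=O)(=O)=O
Why: Phase-transfer permanganate oxidation of a cyclic benzylic ether to the lactone; C1 is activated by both O2 and the electron-rich ring whereas C4 is activated by the ring alone, and the silyl ether and C3–H are inert.

Step 7
Reactants: 12 (3R)-6,8-dimethoxy-3-(11-{[tri(propan-2-yl)silyl]oxy}undecyl)-3,4-dihydro-1H-isochromen-1-one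
Product: 13 (3R)-8-hydroxy-6-methoxy-3-(11-{[tri(propan-2-yl)silyl]oxy}undecyl)-3,4-dihydro-1H-isochromen-1-one
Conditions: BCl3 (1 M in CH2Cl2), CH2Cl2, −78 → 0 °C; then H2O
Reagents that add atoms: none
Why: Chelation-controlled Lewis acid ether cleavage: BCl3 binds between the lactone carbonyl and the peri C8 methoxy oxygen and chloride removes that methyl group only, while the C6 ether has no neighbouring donor and should stay.

Step 8
Reactants: 13 (3R)-8-hydroxy-6-methoxy-3-(11-{[tri(propan-2-yl)silyl]oxy}undecyl)-3,4-dihydro-1H-isochromen-1-one
Product: 14 (3R)-8-hydroxy-3-(11-hydroxyundecyl)-6-methoxy-3,4-dihydro-1H-isochromen-1-one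
Conditions: HF·pyridine, pyridine, THF, 0 °C → rt
Reagents that add atoms: none
Why: Fluoride-driven desilylation (Si–O cleavage) under buffered, non-basic conditions that leave the lactone and the phenol alone; the stereocentre is not involved.

## Compound list

1 | 10-bromodecan-1-ol | OCCCCCCCCCCBr | starting material
2 | [(10-bromodecyl)oxy]tri(propan-2-yl)silane | CC(C)[Si](OCCCCCCCCCCBr)(C(C)C)C(C)C | intermediate
3 | 1-bromo-3,5-dimethoxybenzene | COc1cc(Br)cc(OC)c1 | starting material
4 | (2S)-2-(chloromethyl)oxirane, (S)-epichlorohydrin | ClC[C@@H]1CO1 | starting material
5 | (3,5-dimethoxyphenyl)magnesium bromide | COc1cc(OC)cc([Mg]Br)c1 | intermediate (not isolated)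
6 | (2S)-1-chloro-3-(3,5-dimethoxyphenyl)propan-2-ol, present in the flask as its bromomagnesium alkoxide | COc1cc(OC)cc(C[C@H](O)CCl)c1 | intermediate (not isolated)
7 | (2S)-2-[(3,5-dimethoxyphenyl)methyl]oxirane | COc1cc(OC)cc(C[C@H]2CO2)c1 | intermediate
8 | (10-{[tri(propan-2-yl)silyl]oxy}decyl)magnesium bromide | CC(C)[Si](OCCCCCCCCCC[Mg]Br)(C(C)C)C(C)C | intermediate (not isolated)
9 | (2R)-1-(3,5-dimethoxyphenyl)-13-{[tri(propan-2-yl)silyl]oxy}tridecan-2-ol | COc1cc(OC)cc(C[C@H](O)CCCCCCCCCCCO[Si](C(C)C)(C(C)C)C(C)C)c1 | intermediate
10 | 1-[(2R)-2-(methoxymethoxy)-13-{[tri(propan-2-yl)silyl]oxy}tridecyl]-3,5-dimethoxybenzene | COc1cc(OC)cc(C[C@@H](CCCCCCCCCCCO[Si](C(C)C)(C(C)C)C(C)C)OCOC)c1 | intermediate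
11 | (3R)-6,8-dimethoxy-3-(11-{[tri(propan-2-yl)silyl]oxy}undecyl)-3,4-dihydro-1H-isochromene | COc1cc(OC)c2c(c1)C[C@@H](CCCCCCCCCCCO[Si](C(C)C)(C(C)C)C(C)C)OC2 | intermediate
12 | (3R)-6,8-dimethoxy-3-(11-{[tri(propan-2-yl)silyl]oxy}undecyl)-3,4-dihydro-1H-isochromen-1-one | COc1cc(OC)c2c(c1)C[C@@H](CCCCCCCCCCCO[Si](C(C)C)(C(C)C)C(C)C)OC2=O | intermediate
13 | (3R)-8-hydroxy-6-methoxy-3-(11-{[tri(propan-2-yl)silyl]oxy}undecyl)-3,4-dihydro-1H-isochromen-1-one | COc1cc(O)c2c(c1)C[C@@H](CCCCCCCCCCCO[Si](C(C)C)(C(C)C)C(C)C)OC2=O | intermediate
14 | (3R)-8-hydroxy-3-(11-hydroxyundecyl)-6-methoxy-3,4-dihydro-1H-isochromen-1-one | COc1cc(O)c2c(c1)C[C@@H](CCCCCCCCCCCO)OC2=O | target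

## Step count and risk

Total: 8 steps. Longest linear sequence: 7 steps (3 to 14 through steps 2–8, and equally 1 to 14 through steps 1 and 3–8).

**Step 5 (key step).** The likeliest failures are intermolecular arylation of the oxocarbenium ion by a second electron-rich ring, which would lead to oligomers through diarylmethane links, and acid-promoted loss of the silyl ether. The fallback forms the same C8a–C1 bond with carbon monoxide at the carboxyl level and replaces steps 4, 5 and 6. It sets out from alcohol 9. N-Bromosuccinimide in MeCN at 0 °C should brominate the ring ortho to the side chain and para to a methoxy group, the usual site for such arenes, to give (2R)-1-(2-bromo-3,5-dimethoxyphenyl)-13-{[tri(propan-2-yl)silyl]oxy}tridecan-2-ol F1. Palladium-catalysed carbonylative lactonisation of F1 (Pd(OAc)2, Xantphos, CO, Et3N, toluene, 100 °C), in which the free secondary alcohol captures the acylpalladium intermediate, returns to the route at lactone 12.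

**Step 6.** The likeliest failures are over-oxidation of the electron-rich ring or of C4, and stalling because the lipophilic substrate and the oxidant mix poorly. The fallback separates hydride abstraction from the second oxidation and sets out from isochroman 11. DDQ in wet CH2Cl2 abstracts hydride from C1, and water traps the stabilised oxocarbenium ion as the lactol (3R)-6,8-dimethoxy-3-(11-{[tri(propan-2-yl)silyl]oxy}undecyl)-3,4-dihydro-1H-isochromen-1-ol F2, a mixture of C1 epimers. Oxidation of F2 with catalytic TEMPO and PhI(OAc)2 returns to the route at 12.

**Step 2.** The main risk is erosion of enantiomeric purity if the arylcopper species displaces chloride directly instead of opening the epoxide, because the two pathways lead to mirror-image oxiranes. Homocoupling of the Grignard reagent would lower the yield. The fallback sets the configuration by catalyst-controlled kinetic resolution and starts from bromide 3 through its Grignard reagent 5. Allyl bromide converts 5 into 1,3-dimethoxy-5-(prop-2-en-1-yl)benzene F3. Epoxidation with 3-chloroperbenzoic acid gives racemic 2-[(3,5-dimethoxyphenyl)methyl]oxirane F4. Hydrolytic kinetic resolution of F4 uses water (0.55 equiv) and the acetate of trivalent cobalt with a chiral N,N′-bis(3,5-di-tert-butylsalicylidene)-1,2-cyclohexanediamine ligand, (salen)Co(OAc), in the enantiomeric form that hydrolyses the (R)-epoxide. The (R)-epoxide is removed as (2R)-3-(3,5-dimethoxyphenyl)propane-1,2-diol F5, and the route is rejoined at (S)-epoxide 7. The same resolution could also upgrade a batch of 7 of reduced enantiomeric purity.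

**Step 7.** The risk is cleavage of the second (C6) methyl ether with excess reagent or on warming. Loss of the silyl ether at this stage would do no harm, since it leads directly to 14. The fallback gives up selective cleavage for selective alkylation and sets out from 12. BBr3 in CH2Cl2 (−78 → 0 °C) is expected to cleave both aryl methyl ethers and the silyl ether and give (3R)-6,8-dihydroxy-3-(11-hydroxyundecyl)-3,4-dihydro-1H-isochromen-1-one F6. Iodomethane (1 equiv) and K2CO3 in acetone should then methylate only the C6 phenol, because the C8 phenol is hydrogen-bonded to the lactone carbonyl and the aliphatic alcohol is not deprotonated. This returns to the route at target 14.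

## Further compounds

F1 | step 5 | (2R)-1-(2-bromo-3,5-dimethoxyphenyl)-13-{[tri(propan-2-yl)silyl]oxy}tridecan-2-ol | COc1cc(OC)c(Br)c(C[C@H](O)CCCCCCCCCCCO[Si](C(C)C)(C(C)C)C(C)C)c1
F2 | step 6 | (3R)-6,8-dimethoxy-3-(11-{[tri(propan-2-yl)silyl]oxy}undecyl)-3,4-dihydro-1H-isochromen-1-ol (C1 epimers) | COc1cc(OC)c2c(c1)C[C@@H](CCCCCCCCCCCO[Si](C(C)C)(C(C)C)C(C)C)OC2O
F3 | step 2 | 1,3-dimethoxy-5-(prop-2-en-1-yl)benzene | COc1cc(CC=C)cc(OC)c1
F4 | step 2 | rac-2-[(3,5-dimethoxyphenyl)methyl]oxirane | COc1cc(CC2CO2)cc(OC)c1
F5 | step 2 | (2R)-3-(3,5-dimethoxyphenyl)propane-1,2-diol | COc1cc(C[C@@H](O)CO)cc(OC)c1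
F6 | step 7 | (3R)-6,8-dihydroxy-3-(11-hydroxyundecyl)-3,4-dihydro-1H-isochromen-1-one | Oc1cc(O)c2c(c1)C[C@@H](CCCCCCCCCCCO)OC2=O
A1 | alternative 1 | methyl 2,4-dimethoxy-6-{[(1R)-2-oxocyclododecyl]methyl}benzoate | COC(=O)c1c(OC)cc(OC)cc1C[C@H]1CCCCCCCCCCC1=O
A2 | alternative 1 | methyl 2,4-dimethoxy-6-{[(2R)-13-oxooxacyclotridecan-2-yl]methyl}benzoate | COC(=O)c1c(OC)cc(OC)cc1C[C@H]1CCCCCCCCCCC(=O)O1
A3 | alternative 2 | 6,8-dimethoxy-1H-isochromene-1,3(4H)-dione | COc1cc(OC)c2c(c1)CC(=O)OC2=O
A4 | alternative 2 | 12-(benzyloxy)dodecanal | O=CCCCCCCCCCCCOCc1ccccc1
A5 | alternative 2 | (3R,4S)-3-[11-(benzyloxy)undecyl]-6,8-dimethoxy-1-oxo-3,4-dihydro-1H-isochromene-4-carboxylic acid | COc1cc(OC)c2c(c1)[C@H](C(=O)O)[C@@H](CCCCCCCCCCCOCc3ccccc3)OC2=O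
A6 | alternative 3 | 6-[(6R)-17-(benzyloxy)-6-{[tert-butyl(dimethyl)silyl]oxy}-2,4-dioxoheptadecyl]-2,2-dimethyl-4H-1,3-dioxin-4-one | CC1(C)OC(=O)C=C(O1)CC(=O)CC(=O)C[C@@H](CCCCCCCCCCCOCc1ccccc1)O[Si](C)(C)C(C)(C)C
A7 | alternative 3 | 5-[(2R)-13-(benzyloxy)-2-{[tert-butyl(dimethyl)silyl]oxy}tridecyl]-7-hydroxy-2,2-dimethyl-4H-1,3-benzodioxin-4-one | CC1(C)OC(=O)c2c(O1)cc(O)cc2C[C@@H](CCCCCCCCCCCOCc3ccccc3)O[Si](C)(C)C(C)(C)C
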